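**Retrosynthetic overview**
1. Target 31 ← global desilylation of trans-lactone 30 ← lactonisation and C3 equilibration of γ-hydroxy tert-butyl ester 28 ← reduction of imide ester 27.
2. Key disconnection, lactone C3–C4: iron-mediated oxidative heterocoupling of two enolate α-carbons, imide 13 (auxiliary fixes C4) and tert-butyl ester 26.
3. 13 ← magnesium-catalysed anti-aldol of aryloxyacetyl imide 5 with silylated vanillin 2 (erythro glycerol unit), then reduction, silylation and auxiliary exchange.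
4. 26 ← Negishi coupling of bromide 24 ← acid-induced trans ring closure of diol 22 ← Evans syn-aldol of arylacetyl imide 19 with 2.
5. Ring order: dihydrobenzofuran first (step 14), lactone last (step 19); all benzene rings are bought.

Assumption: the SMILES is read as lactone (3R,4R), dihydrobenzofuran (2S,3R)-trans and glycerol unit (1R,2S)-erythro; 4, 11 and the organozinc solution 25 are taken as catalogue items.

Abbreviations: TIPS = triisopropylsilyl; TBS = tert-butyldimethylsilyl; MOM = methoxymethyl; Piv = pivaloyl.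
ArG = 4-({(1R,2S)-1,3-bis(tert-butyldimethylsilyloxy)-1-[3-methoxy-4-(triisopropylsilyloxy)phenyl]propan-2-yl}oxy)-3-methoxyphenyl.
ArP = (2S,3R)-3-[(tert-butyldimethylsilyloxy)methyl]-7-methoxy-2-[3-methoxy-4-(triisopropylsilyloxy)phenyl]-2,3-dihydro-1-benzofuran-5-yl.

**Route**

Step 1
Reactants: 1 vanillin
Product: 2 3-methoxy-4-(triisopropylsilyloxy)benzaldehyde
Conditions: TIPSCl (1.1 equiv), imidazole (2.2 equiv), DMF, rt
Reagents that add atoms: triisopropylsilyl chloride, CC(C)[Si](Cl)(C(C)C)C(C)C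
Why: Imidazole-promoted O-silylation of the phenol gives an aryl silyl ether that survives the bases, hydrides and acids used later and falls to fluoride at the end; no stereocentre is involved.

Step 2
Reactants: 3 methyl 3-(4-hydroxy-3-methoxyphenyl)propanoate; 4 (S)-4-benzyl-3-(chloroacetyl)oxazolidin-2-one
Product: 5 (S)-4-benzyl-3-{[2-methoxy-4-(3-methoxy-3-oxopropyl)phenoxy]acetyl}oxazolidin-2-one
Conditions: K2CO3 (1.5 equiv), NaI (10 mol %), MeCN, 40 °C
Reagents that add atoms: none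
Why: Williamson ether synthesis in which the phenoxide displaces the carbonyl-activated primary chloride by SN2 (iodide catalysis) faster than it attacks the imide carbonyl; the auxiliary stereocentre is untouched.

Step 3
Reactants: 5 (S)-4-benzyl-3-{[2-methoxy-4-(3-methoxy-3-oxopropyl)phenoxy]acetyl}oxazolidin-2-one; 2 3-methoxy-4-(triisopropylsilyloxy)benzaldehyde
Product: 7 (S)-4-benzyl-3-{(2R,3R)-3-hydroxy-2-[2-methoxy-4-(3-methoxy-3-oxopropyl)phenoxy]-3-[3-methoxy-4-(triisopropylsilyloxy)phenyl]propanoyl}oxazolidin-2-one, via trimethylsilyl ether 6 (not isolated)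
Conditions: MgCl2 (20 mol %), Et3N (2 equiv), TMSCl (1.5 equiv), EtOAc, rt, 24 h; then 1 M HCl, THF, rt
Reagents that add atoms: none
Why: Evans magnesium-halide-catalysed direct anti-aldol, in which the MgCl2-chelated Z-enolate of the (S)-benzyl imide is attacked by the non-enolisable aldehyde on the face opposite the benzyl group through a boat-like transition state and the aldolate is trapped as its silyl ether, setting C2 (R) and C3 (R), i.e. the erythro aryloxy alcohol.

Step 4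
Reactants: 7 (S)-4-benzyl-3-{(2R,3R)-3-hydroxy-2-[2-methoxy-4-(3-methoxy-3-oxopropyl)phenoxy]-3-[3-methoxy-4-(triisopropylsilyloxy)phenyl]propanoyl}oxazolidin-2-one
Product: 8 methyl 3-[4-({(1R,2S)-1,3-dihydroxy-1-[3-methoxy-4-(triisopropylsilyloxy)phenyl]propan-2-yl}oxy)-3-methoxyphenyl]propanoate
Conditions: NaBH4 (3 equiv), THF/H2O (4:1), 0 °C → rt
Reagents that add atoms: none
Why: Reductive removal of the auxiliary, in which borohydride in aqueous THF reduces the activated N-acyl oxazolidinone to the primary alcohol but not the methyl ester; no enolisation occurs, so both stereocentres are kept.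

Step 5
Reactants: 8 methyl 3-[4-({(1R,2S)-1,3-dihydroxy-1-[3-methoxy-4-(triisopropylsilyloxy)phenyl]propan-2-yl}oxy)-3-methoxyphenyl]propanoate
Product: 9 methyl 3-ArG-propanoate
Conditions: TBSOTf (2.4 equiv), 2,6-lutidine (3 equiv), CH2Cl2, −78 → 0 °C
Reagents that add atoms: tert-butyldimethylsilyl triflate, CC(C)(C)[Si](C)(C)OS(=O)(=O)C(F)(F)F
Why: Silyl triflate silylation protects the primary and the hindered benzylic secondary alcohol as ethers that tolerate the strong base and hydride steps ahead; buffered low-temperature conditions avoid benzylic ionisation.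

Step 6
Reactants: 9 methyl 3-ArG-propanoate
Product: 10 3-ArG-propanoic acid
Conditions: LiOH·H2O (3 equiv), THF/H2O (3:1), 0 °C → rt; then 1 M HCl to pH 3
Reagents that add atoms: lithium hydroxide, [Li+].[OH-]
Why: Saponification of the unhindered methyl ester; the alkyl TBS ethers and the bulky aryl TIPS ether survive cold aqueous LiOH.

Step 7
Reactants: 10 3-ArG-propanoic acid; 11 (S)-4-benzyloxazolidin-2-one
Product: 13 (S)-4-benzyl-3-(3-ArG-propanoyl)oxazolidin-2-one, via mixed pivalic anhydride 12 (not isolated)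
Conditions: PivCl (1.1 equiv), Et3N (2.5 equiv), THF, −20 °C; then 11 (1.1 equiv), LiCl (1.2 equiv), rt
Reagents that add atoms: none
Why: Mixed-anhydride N-acylation of the oxazolidinone (LiCl/Et3N protocol), with attack at the less hindered carbonyl of the pivalic mixed anhydride, installs the auxiliary that will control lactone C4.

Step 8
Reactants: 14 2-allyl-6-methoxyphenol
Product: 15 2-allyl-4-bromo-6-methoxyphenol
Conditions: NBS (1.0 equiv), MeCN, 0 °C
Reagents that add atoms: N-bromosuccinimide, O=C1CCC(=O)N1Br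
Why: Electrophilic aromatic bromination goes para to the free phenol because both ortho positions are blocked, and the ring reacts much faster than the allyl group.

Step 9
Reactants: 15 2-allyl-4-bromo-6-methoxyphenol
Product: 16 1-allyl-5-bromo-3-methoxy-2-(methoxymethoxy)benzene
Conditions: MOMCl (1.3 equiv), iPr2NEt (1.6 equiv), CH2Cl2, 0 °C → rt
Reagents that add atoms: chloromethyl methyl ether, COCCl
Why: MOM acetal formation masks the phenol through the oxidation and the boron aldol and is later removed by the same acid that closes the furan ring.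

Step 10
Reactants: 16 1-allyl-5-bromo-3-methoxy-2-(methoxymethoxy)benzene
Product: 17 [5-bromo-3-methoxy-2-(methoxymethoxy)phenyl]acetic acid
Conditions: RuCl3·xH2O (2 mol %), NaIO4 (4.1 equiv), EtOAc/MeCN/H2O (2:2:3), rt
Reagents that add atoms: sodium periodate, [Na+].[O-]I(=O)(=O)=O; water, O
Why: Catalytic ruthenium tetroxide oxidative cleavage turns the terminal alkene into the arylacetic acid, the alkene reacting far faster than the brominated ring or the acetal.

Step 11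
Reactants: 17 [5-bromo-3-methoxy-2-(methoxymethoxy)phenyl]acetic acid; 11 (S)-4-benzyloxazolidin-2-one
Product: 19 (S)-4-benzyl-3-{[5-bromo-3-methoxy-2-(methoxymethoxy)phenyl]acetyl}oxazolidin-2-one, via mixed pivalic anhydride 18 (not isolated)
Conditions: PivCl (1.1 equiv), Et3N (2.5 equiv), THF, −20 °C; then 11 (1.1 equiv), LiCl (1.2 equiv), rt
Reagents that add atoms: none
Why: The same mixed-anhydride N-acylation gives the arylacetyl imide needed for the auxiliary-controlled aldol.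

Step 12
Reactants: 19 (S)-4-benzyl-3-{[5-bromo-3-methoxy-2-(methoxymethoxy)phenyl]acetyl}oxazolidin-2-one; 2 3-methoxy-4-(triisopropylsilyloxy)benzaldehyde
Product: 21 (S)-4-benzyl-3-{(2S,3S)-2-[5-bromo-3-methoxy-2-(methoxymethoxy)phenyl]-3-hydroxy-3-[3-methoxy-4-(triisopropylsilyloxy)phenyl]propanoyl}oxazolidin-2-one, via dibutylboron aldolate 20 (not isolated)
Conditions: Bu2BOTf (1.2 equiv), iPr2NEt (1.4 equiv), CH2Cl2, −78 → 0 °C; 2 (1.2 equiv), −78 → 0 °C; then pH 7 buffer, MeOH, 30% H2O2, 0 °C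
Reagents that add atoms: none
Why: Evans boron syn-aldol, in which the Z-dibutylboron enolate reacts through a Zimmerman–Traxler chair with the auxiliary carbonyl turned away, giving the (2S,3S) adduct whose C2 becomes C3 (R) of the dihydrobenzofuran.

Step 13
Reactants: 21 (S)-4-benzyl-3-{(2S,3S)-2-[5-bromo-3-methoxy-2-(methoxymethoxy)phenyl]-3-hydroxy-3-[3-methoxy-4-(triisopropylsilyloxy)phenyl]propanoyl}oxazolidin-2-one
Product: 22 (1S,2R)-2-[5-bromo-3-methoxy-2-(methoxymethoxy)phenyl]-1-[3-methoxy-4-(triisopropylsilyloxy)phenyl]propane-1,3-diol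
Conditions: LiBH4 (2 equiv), MeOH (2 equiv), THF, 0 °C
Reagents that add atoms: none
Why: Reductive cleavage of the N-acyl oxazolidinone gives the 1,3-diol without enolising the α-aryl centre, so its configuration is kept (the descriptor changes only because priorities change).

Step 14
Reactants: 22 (1S,2R)-2-[5-bromo-3-methoxy-2-(methoxymethoxy)phenyl]-1-[3-methoxy-4-(triisopropylsilyloxy)phenyl]propane-1,3-diol
Product: 23 {(2S,3R)-5-bromo-7-methoxy-2-[3-methoxy-4-(triisopropylsilyloxy)phenyl]-2,3-dihydro-1-benzofuran-3-yl}methanol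
Conditions: HCl (1 M in MeOH), 40 °C
Reagents that add atoms: none
Why: Acid cleaves the MOM acetal and ionises the electron-rich benzylic alcohol, and 5-exo capture of the cation by the phenol oxygen (SN1 cycloetherification) places the aryl group anti to the fixed C3 substituent, giving the 2,3-trans ring with C2 (S).

Step 15
Reactants: 23 {(2S,3R)-5-bromo-7-methoxy-2-[3-methoxy-4-(triisopropylsilyloxy)phenyl]-2,3-dihydro-1-benzofuran-3-yl}methanol
Product: 24 (2S,3R)-5-bromo-3-[(tert-butyldimethylsilyloxy)methyl]-7-methoxy-2-[3-methoxy-4-(triisopropylsilyloxy)phenyl]-2,3-dihydro-1-benzofuran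
Conditions: TBSCl (1.3 equiv), imidazole (2.5 equiv), DMF, rt
Reagents that add atoms: tert-butyldimethylsilyl chloride, CC(C)(C)[Si](C)(C)Cl
Why: Silylation of the primary alcohol removes the last acidic proton before the organozinc and amide-base steps.

Step 16
Reactants: 24 (2S,3R)-5-bromo-3-[(tert-butyldimethylsilyloxy)methyl]-7-methoxy-2-[3-methoxy-4-(triisopropylsilyloxy)phenyl]-2,3-dihydro-1-benzofuran; 25 (3-tert-butoxy-3-oxopropyl)zinc bromide
Product: 26 tert-butyl 3-ArP-propanoate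
Conditions: 25 (1.6 equiv, 0.5 M in THF), Pd(OAc)2 (3 mol %), SPhos (6 mol %), THF, 50 °C
Reagents that add atoms: none
Why: Negishi cross-coupling of the unhindered aryl bromide with the ester-bearing primary alkylzinc installs the propanoate arm under neutral conditions that leave all silyl ethers and both ring stereocentres intact.

Step 17
Reactants: 13 (S)-4-benzyl-3-(3-ArG-propanoyl)oxazolidin-2-one; 26 tert-butyl 3-ArP-propanoate
Product: 27 tert-butyl (2RS,3R)-4-[(S)-4-benzyl-2-oxooxazolidin-3-yl]-3-(ArG-methyl)-2-(ArP-methyl)-4-oxobutanoate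
Conditions: 13 (1.0 equiv), 26 (1.3 equiv), LiN(iPr)2 (2.5 equiv), THF, −78 °C, 30 min; then Fe(acac)3 (2.4 equiv), −78 °C → rt
Reagents that add atoms: none
Why: Oxidative intermolecular enolate heterocoupling, in which both lithium enolates are formed and single-electron oxidation by trivalent iron converts one nucleophilic α-carbon into an electrophilic α-carbonyl radical that the other enolate captures; the chelated Z-enolate of the (S)-benzyl imide reacts on the face opposite the benzyl group, fixing the future lactone C4 as R, while the ester α-centre forms as an epimer mixture that step 19 corrects.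

Step 18
Reactants: 27 tert-butyl (2RS,3R)-4-[(S)-4-benzyl-2-oxooxazolidin-3-yl]-3-(ArG-methyl)-2-(ArP-methyl)-4-oxobutanoate
Product: 28 tert-butyl (2RS,3R)-3-(ArG-methyl)-4-hydroxy-2-(ArP-methyl)butanoate
Conditions: LiBH4 (2 equiv), MeOH (2 equiv), THF, 0 °C
Reagents that add atoms: none
Why: Chemoselective hydride reduction, the imide carbonyl being reduced to the primary alcohol far faster than the hindered tert-butyl ester, which turns the auxiliary-bearing carbonyl into the lactone CH2–O carbon without touching C3.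

Step 19
Reactants: 28 tert-butyl (2RS,3R)-3-(ArG-methyl)-4-hydroxy-2-(ArP-methyl)butanoate
Product: 30 (3R,4R)-4-(ArG-methyl)-3-(ArP-methyl)oxolan-2-one, via lactone epimer mixture 29 (not isolated)
Conditions: KOtBu (0.5 equiv), THF, 0 °C → rt; then NH4Cl (aq)
Reagents that add atoms: none
Why: Alkoxide-catalysed intramolecular transesterification (5-exo lactonisation with loss of tert-butoxide) followed by enolate equilibration at C3 funnels both epimers to the thermodynamically preferred trans-3,4-dibenzyl lactone, setting C3 as R relative to the fixed C4.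

Step 20
Reactants: 30 (3R,4R)-4-(ArG-methyl)-3-(ArP-methyl)oxolan-2-one
Product: 31 CNP0265599.1, (3R,4R)-4-[4-({(1R,2S)-1,3-dihydroxy-1-(4-hydroxy-3-methoxyphenyl)propan-2-yl}oxy)-3-methoxybenzyl]-3-{[(2S,3R)-2-(4-hydroxy-3-methoxyphenyl)-3-(hydroxymethyl)-7-methoxy-2,3-dihydro-1-benzofuran-5-yl]methyl}oxolan-2-one
Conditions: Bu4NF (8 equiv), AcOH (8 equiv), THF, 0 °C → rt
Reagents that add atoms: none
Why: Fluoride-mediated cleavage of the two aryl TIPS and three alkyl TBS ethers, buffered with acetic acid so that the lactone, the benzylic alcohol, the benzylic aryl ether and the trans C3 centre are not disturbed.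

**Compound list**
1 | vanillin (4-hydroxy-3-methoxybenzaldehyde) | COc1cc(C=O)ccc1O | starting material
2 | 3-methoxy-4-(triisopropylsilyloxy)benzaldehyde | COc1cc(C=O)ccc1O[Si](C(C)C)(C(C)C)C(C)C | intermediate
3 | methyl 3-(4-hydroxy-3-methoxyphenyl)propanoate | COC(=O)CCc1ccc(O)c(OC)c1 | starting material
4 | (S)-4-benzyl-3-(chloroacetyl)oxazolidin-2-one | ClCC(=O)N1[C@@H](Cc2ccccc2)COC1=O | starting material
5 | (S)-4-benzyl-3-{[2-methoxy-4-(3-methoxy-3-oxopropyl)phenoxy]acetyl}oxazolidin-2-one | COC(=O)CCc1ccc(OCC(=O)N2[C@@H](Cc3ccccc3)COC2=O)c(OC)c1 | intermediate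
6 | 3-O-trimethylsilyl ether of 7 | COc1cc([C@@H](O[Si](C)(C)C)[C@H](C(=O)N2[C@@H](Cc3ccccc3)COC2=O)Oc2ccc(CCC(=O)OC)cc2OC)ccc1O[Si](C(C)C)(C(C)C)C(C)C | intermediate (not isolated)
7 | (S)-4-benzyl-3-{(2R,3R)-3-hydroxy-2-[2-methoxy-4-(3-methoxy-3-oxopropyl)phenoxy]-3-[3-methoxy-4-(triisopropylsilyloxy)phenyl]propanoyl}oxazolidin-2-one | COc1cc([C@@H](O)[C@H](C(=O)N2[C@@H](Cc3ccccc3)COC2=O)Oc2ccc(CCC(=O)OC)cc2OC)ccc1O[Si](C(C)C)(C(C)C)C(C)C | intermediate
8 | methyl 3-[4-({(1R,2S)-1,3-dihydroxy-1-[3-methoxy-4-(triisopropylsilyloxy)phenyl]propan-2-yl}oxy)-3-methoxyphenyl]propanoate | COc1cc([C@@H](O)[C@H](CO)Oc2ccc(CCC(=O)OC)cc2OC)ccc1O[Si](C(C)C)(C(C)C)C(C)C | intermediate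
9 | methyl 3-ArG-propanoate | COc1cc([C@@H](O[Si](C)(C)C(C)(C)C)[C@H](CO[Si](C)(C)C(C)(C)C)Oc2ccc(CCC(=O)OC)cc2OC)ccc1O[Si](C(C)C)(C(C)C)C(C)C | intermediate
10 | 3-ArG-propanoic acid | COc1cc([C@@H](O[Si](C)(C)C(C)(C)C)[C@H](CO[Si](C)(C)C(C)(C)C)Oc2ccc(CCC(=O)O)cc2OC)ccc1O[Si](C(C)C)(C(C)C)C(C)C | intermediate
11 | (S)-4-benzyloxazolidin-2-one | O=C1N[C@@H](Cc2ccccc2)CO1 | starting material
12 | 3-ArG-propanoic pivalic anhydride | COc1cc([C@@H](O[Si](C)(C)C(C)(C)C)[C@H](CO[Si](C)(C)C(C)(C)C)Oc2ccc(CCC(=O)OC(=O)C(C)(C)C)cc2OC)ccc1O[Si](C(C)C)(C(C)C)C(C)C | intermediate (not isolated)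
13 | (S)-4-benzyl-3-(3-ArG-propanoyl)oxazolidin-2-one | COc1cc([C@@H](O[Si](C)(C)C(C)(C)C)[C@H](CO[Si](C)(C)C(C)(C)C)Oc2ccc(CCC(=O)N3[C@@H](Cc4ccccc4)COC3=O)cc2OC)ccc1O[Si](C(C)C)(C(C)C)C(C)C | intermediate
14 | 2-allyl-6-methoxyphenol (o-eugenol) | C=CCc1cccc(OC)c1O | starting material
15 | 2-allyl-4-bromo-6-methoxyphenol | C=CCc1cc(Br)cc(OC)c1O | intermediate
16 | 1-allyl-5-bromo-3-methoxy-2-(methoxymethoxy)benzene | C=CCc1cc(Br)cc(OC)c1OCOC | intermediate
17 | [5-bromo-3-methoxy-2-(methoxymethoxy)phenyl]acetic acid | OC(=O)Cc1cc(Br)cc(OC)c1OCOC | intermediate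
18 | [5-bromo-3-methoxy-2-(methoxymethoxy)phenyl]acetic pivalic anhydride | CC(C)(C)C(=O)OC(=O)Cc1cc(Br)cc(OC)c1OCOC | intermediate (not isolated)
19 | (S)-4-benzyl-3-{[5-bromo-3-methoxy-2-(methoxymethoxy)phenyl]acetyl}oxazolidin-2-one | O=C(Cc1cc(Br)cc(OC)c1OCOC)N1[C@@H](Cc2ccccc2)COC1=O | intermediate
20 | O-dibutylboryl aldolate of 21 | O=C([C@@H](c1cc(Br)cc(OC)c1OCOC)[C@H](OB(CCCC)CCCC)c1ccc(O[Si](C(C)C)(C(C)C)C(C)C)c(OC)c1)N1[C@@H](Cc2ccccc2)COC1=O | intermediate (not isolated)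
21 | (S)-4-benzyl-3-{(2S,3S)-2-[5-bromo-3-methoxy-2-(methoxymethoxy)phenyl]-3-hydroxy-3-[3-methoxy-4-(triisopropylsilyloxy)phenyl]propanoyl}oxazolidin-2-one | O=C([C@@H](c1cc(Br)cc(OC)c1OCOC)[C@H](O)c1ccc(O[Si](C(C)C)(C(C)C)C(C)C)c(OC)c1)N1[C@@H](Cc2ccccc2)COC1=O | intermediate
22 | (1S,2R)-2-[5-bromo-3-methoxy-2-(methoxymethoxy)phenyl]-1-[3-methoxy-4-(triisopropylsilyloxy)phenyl]propane-1,3-diol | OC[C@@H](c1cc(Br)cc(OC)c1OCOC)[C@H](O)c1ccc(O[Si](C(C)C)(C(C)C)C(C)C)c(OC)c1 | intermediate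
23 | {(2S,3R)-5-bromo-7-methoxy-2-[3-methoxy-4-(triisopropylsilyloxy)phenyl]-2,3-dihydro-1-benzofuran-3-yl}methanol | Brc1cc(OC)c2c(c1)[C@H](CO)[C@@H](c1ccc(O[Si](C(C)C)(C(C)C)C(C)C)c(OC)c1)O2 | intermediate
24 | (2S,3R)-5-bromo-3-[(tert-butyldimethylsilyloxy)methyl]-7-methoxy-2-[3-methoxy-4-(triisopropylsilyloxy)phenyl]-2,3-dihydro-1-benzofuran (ArP–Br) | Brc1cc(OC)c2c(c1)[C@H](CO[Si](C)(C)C(C)(C)C)[C@@H](c1ccc(O[Si](C(C)C)(C(C)C)C(C)C)c(OC)c1)O2 | intermediate
25 | (3-tert-butoxy-3-oxopropyl)zinc bromide | CC(C)(C)OC(=O)CC[Zn]Br | starting material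
26 | tert-butyl 3-ArP-propanoate | CC(C)(C)OC(=O)CCc1cc(OC)c2c(c1)[C@H](CO[Si](C)(C)C(C)(C)C)[C@@H](c1ccc(O[Si](C(C)C)(C(C)C)C(C)C)c(OC)c1)O2 | intermediate
27 | tert-butyl (2RS,3R)-4-[(S)-4-benzyl-2-oxooxazolidin-3-yl]-3-(ArG-methyl)-2-(ArP-methyl)-4-oxobutanoate (C2 epimer mixture) | COc1cc([C@@H](O[Si](C)(C)C(C)(C)C)[C@H](CO[Si](C)(C)C(C)(C)C)Oc2ccc(C[C@@H](C(=O)N3[C@@H](Cc4ccccc4)COC3=O)C(C(=O)OC(C)(C)C)Cc3cc(OC)c4c(c3)[C@H](CO[Si](C)(C)C(C)(C)C)[C@@H](c3ccc(O[Si](C(C)C)(C(C)C)C(C)C)c(OC)c3)O4)cc2OC)ccc1O[Si](C(C)C)(C(C)C)C(C)C | intermediate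
28 | tert-butyl (2RS,3R)-3-(ArG-methyl)-4-hydroxy-2-(ArP-methyl)butanoate (C2 epimer mixture) | COc1cc([C@@H](O[Si](C)(C)C(C)(C)C)[C@H](CO[Si](C)(C)C(C)(C)C)Oc2ccc(C[C@@H](CO)C(C(=O)OC(C)(C)C)Cc3cc(OC)c4c(c3)[C@H](CO[Si](C)(C)C(C)(C)C)[C@@H](c3ccc(O[Si](C(C)C)(C(C)C)C(C)C)c(OC)c3)O4)cc2OC)ccc1O[Si](C(C)C)(C(C)C)C(C)C | intermediate
29 | (3RS,4R)-4-(ArG-methyl)-3-(ArP-methyl)oxolan-2-one (C3 epimer mixture) | COc1cc([C@@H](O[Si](C)(C)C(C)(C)C)[C@H](CO[Si](C)(C)C(C)(C)C)Oc2ccc(C[C@H]3COC(=O)C3Cc3cc(OC)c4c(c3)[C@H](CO[Si](C)(C)C(C)(C)C)[C@@H](c3ccc(O[Si](C(C)C)(C(C)C)C(C)C)c(OC)c3)O4)cc2OC)ccc1O[Si](C(C)C)(C(C)C)C(C)C | intermediate (not isolated)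
30 | (3R,4R)-4-(ArG-methyl)-3-(ArP-methyl)oxolan-2-one | COc1cc([C@@H](O[Si](C)(C)C(C)(C)C)[C@H](CO[Si](C)(C)C(C)(C)C)Oc2ccc(C[C@H]3COC(=O)[C@@H]3Cc3cc(OC)c4c(c3)[C@H](CO[Si](C)(C)C(C)(C)C)[C@@H](c3ccc(O[Si](C(C)C)(C(C)C)C(C)C)c(OC)c3)O4)cc2OC)ccc1O[Si](C(C)C)(C(C)C)C(C)C | intermediate
31 | CNP0265599.1, (3R,4R)-4-[4-({(1R,2S)-1,3-dihydroxy-1-(4-hydroxy-3-methoxyphenyl)propan-2-yl}oxy)-3-methoxybenzyl]-3-{[(2S,3R)-2-(4-hydroxy-3-methoxyphenyl)-3-(hydroxymethyl)-7-methoxy-2,3-dihydro-1-benzofuran-5-yl]methyl}oxolan-2-one | COc1cc([C@@H](O)[C@H](CO)Oc2ccc(C[C@H]3COC(=O)[C@@H]3Cc3cc(OC)c4c(c3)[C@H](CO)[C@@H](c3ccc(O)c(OC)c3)O4)cc2OC)ccc1O | target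

**Step count and risks**

Total step count: 20 (step 1; steps 2–7 to imide 13; steps 8–16 to ester 26; steps 17–20 endgame).
Longest linear sequence: 13 steps (14 → 31 through steps 8–20).

Most likely to fail, first: step 17. Two large, heavily silylated enolates must cross-couple rather than homo-dimerise, and yields in this reaction class are moderate at best. The fallback replaces the oxidation by a polar displacement on a pre-oxidised partner. It sets out from ester 26, which is deprotonated with LiN(iPr)2 in THF at −78 °C and brominated with CBr4 to give tert-butyl (2RS)-2-bromo-3-ArP-propanoate F1. The sodium enolate of imide 13 (NaN(SiMe3)2, THF, −78 → −20 °C) then displaces the bromide by SN2 with the same auxiliary-controlled facial sense. This comes back to the route at 27, and the mixed ester α-centre is again corrected in step 19.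

Second: step 3. Aryloxyacetyl imides and an electron-rich aldehyde lie at the edge of the documented scope of the magnesium-catalysed anti-aldol, so the anti/syn ratio or the facial control may erode. The fallback uses a syn-aldol followed by inversion. It sets out from phenol 3, which is alkylated (K2CO3, NaI, MeCN) with the commercial (R)-enantiomer of 4 to give (R)-4-benzyl-3-{[2-methoxy-4-(3-methoxy-3-oxopropyl)phenoxy]acetyl}oxazolidin-2-one F2. A Bu2BOTf/iPr2NEt syn-aldol with 2 gives the threo adduct (R)-4-benzyl-3-{(2R,3S)-3-hydroxy-2-[2-methoxy-4-(3-methoxy-3-oxopropyl)phenoxy]-3-[3-methoxy-4-(triisopropylsilyloxy)phenyl]propanoyl}oxazolidin-2-one F3. Mitsunobu inversion of the benzylic alcohol (4-nitrobenzoic acid, PPh3, DIAD, THF, 0 °C) gives the (2R,3R) 4-nitrobenzoate F4. NaBH4 in THF/H2O removes the auxiliary to give methyl 3-[4-({(1R,2S)-3-hydroxy-1-[3-methoxy-4-(triisopropylsilyloxy)phenyl]-1-(4-nitrobenzoyloxy)propan-2-yl}oxy)-3-methoxyphenyl]propanoate F5. K2CO3 in MeOH at 0 °C cleaves the nitrobenzoate, which comes back to the route at diol 8.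

Third: step 19. Alkoxide attack on a tert-butyl ester may be slow, and the basic medium may strip or shift silyl groups before lactonisation is complete. The fallback cleaves the ester first and closes the ring by acid activation. It sets out from 28, which is treated with TMSOTf and 2,6-lutidine in CH2Cl2 at 0 °C and worked up with aqueous citric acid to give (2RS,3R)-3-(ArG-methyl)-4-hydroxy-2-(ArP-methyl)butanoic acid F6. Carbodiimide lactonisation (EDC·HCl, DMAP, CH2Cl2) gives lactone mixture 29, which is equilibrated with DBU in toluene at 80 °C. This comes back to the route at 30.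

Further compounds
F1 | step 17 | tert-butyl (2RS)-2-bromo-3-ArP-propanoate | CC(C)(C)OC(=O)C(Br)Cc1cc(OC)c2c(c1)[C@H](CO[Si](C)(C)C(C)(C)C)[C@@H](c1ccc(O[Si](C(C)C)(C(C)C)C(C)C)c(OC)c1)O2
F2 | step 3 | (R)-4-benzyl-3-{[2-methoxy-4-(3-methoxy-3-oxopropyl)phenoxy]acetyl}oxazolidin-2-one | COC(=O)CCc1ccc(OCC(=O)N2[C@H](Cc3ccccc3)COC2=O)c(OC)c1
F3 | step 3 | (R)-4-benzyl-3-{(2R,3S)-3-hydroxy-2-[2-methoxy-4-(3-methoxy-3-oxopropyl)phenoxy]-3-[3-methoxy-4-(triisopropylsilyloxy)phenyl]propanoyl}oxazolidin-2-one | COc1cc([C@H](O)[C@H](C(=O)N2[C@H](Cc3ccccc3)COC2=O)Oc2ccc(CCC(=O)OC)cc2OC)ccc1O[Si](C(C)C)(C(C)C)C(C)C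
F4 | step 3 | (R)-4-benzyl-3-{(2R,3R)-2-[2-methoxy-4-(3-methoxy-3-oxopropyl)phenoxy]-3-[3-methoxy-4-(triisopropylsilyloxy)phenyl]-3-(4-nitrobenzoyloxy)propanoyl}oxazolidin-2-one | COc1cc([C@@H](OC(=O)c2ccc(cc2)[N+](=O)[O-])[C@H](C(=O)N2[C@H](Cc3ccccc3)COC2=O)Oc2ccc(CCC(=O)OC)cc2OC)ccc1O[Si](C(C)C)(C(C)C)C(C)C
F5 | step 3 | methyl 3-[4-({(1R,2S)-3-hydroxy-1-[3-methoxy-4-(triisopropylsilyloxy)phenyl]-1-(4-nitrobenzoyloxy)propan-2-yl}oxy)-3-methoxyphenyl]propanoate | COc1cc([C@@H](OC(=O)c2ccc(cc2)[N+](=O)[O-])[C@H](CO)Oc2ccc(CCC(=O)OC)cc2OC)ccc1O[Si](C(C)C)(C(C)C)C(C)C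
F6 | step 19 | (2RS,3R)-3-(ArG-methyl)-4-hydroxy-2-(ArP-methyl)butanoic acid | COc1cc([C@@H](O[Si](C)(C)C(C)(C)C)[C@H](CO[Si](C)(C)C(C)(C)C)Oc2ccc(C[C@@H](CO)C(C(=O)O)Cc3cc(OC)c4c(c3)[C@H](CO[Si](C)(C)C(C)(C)C)[C@@H](c3ccc(O[Si](C(C)C)(C(C)C)C(C)C)c(OC)c3)O4)cc2OC)ccc1O[Si](C(C)C)(C(C)C)C(C)C
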